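**Retrosynthetic overview**

1. Locants used below: C1 = benzylic carbinol carbon, C2 = adjacent methine, C3 = OCH2, C4 = allylic CH2, C5=C6 = styrenyl alkene. The ester C3–O bond is made late by Mitsunobu union of alcohol 13 with the (Z)-acid 20, and both silyl ethers leave in the last step.
2. C3 is carried at the acyl oxidation level as the imide carbonyl of an (S)-4-benzyloxazolidinone and is reduced to CH2OH after the key step, with recovery of the auxiliary.
3. Key disconnection: C1–C2 together with C4–C5 in one flask, from alkenylborane 7, acrylimide 4 and 3,4-dimethoxybenzaldehyde 8 (alkenyl 1,4-addition, then boron aldol).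
4. Enabling feature: O–C3–C2(H)–C1(OH)–aryl is a β-hydroxy-acyl (aldol) array, and C2 also carries C4H2 bound to the sp2 carbon C5. C3–C2–C4 is therefore an acrylic acid unit whose α-carbon C2 becomes an enolate when the styryl group is delivered to C4.
5. Rings: none is formed. Both benzene rings are bought; the oxazolidinone and 9-BBN rings are temporary carriers that leave in steps 5 and 3. Acid 20 comes from crotonaldehyde (α-iodination fixes the geometry, then reduction, silylation, I–Li exchange and CO2).

Key step: step 3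

Remark: the target is a syn aldol array, (S) at C1 and (R) at C2. C2 is (S) while C3 is an imide carbonyl and becomes (R) on reduction only through the priority rules. 9-BBN-H is sold as the dimer and written here as the monomer.

**Route**

Step 1
Reactants: 1 (S)-4-benzyl-1,3-oxazolidin-2-one; 2 acryloyl chloride
Product: 4 (S)-3-acryloyl-4-benzyl-1,3-oxazolidin-2-one, via bromomagnesium amide 3 (not isolated)
Conditions: MeMgBr (1.0 equiv), THF, −78 → 0 °C; then 2, −78 → 0 °C
Reagents that add atoms: none
Why: N-acylation of the magnesium amide of the oxazolidinone by the acid chloride; the bromomagnesium counter-ion keeps conjugate addition and polymerisation of the acrylimide low, and the C4 stereocentre of the ring is not touched.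

Step 2
Reactants: 5 1-ethynyl-4-methoxybenzene; 6 9-borabicyclo[3.3.1]nonane (9-BBN-H)
Product: 7 9-[(E)-2-(4-methoxyphenyl)ethenyl]-9-borabicyclo[3.3.1]nonane
Conditions: 5 (2 equiv), THF, 0 °C → rt; THF and excess 5 removed in vacuo; used as a toluene solution under argon
Reagents that add atoms: none
Why: syn, anti-Markovnikov hydroboration of a terminal arylalkyne puts boron on the terminal carbon and gives the (E)-alkenylborane; the excess of alkyne suppresses geminal dihydroboration.

Step 3
Reactants: 4 (S)-3-acryloyl-4-benzyl-1,3-oxazolidin-2-one; 7 9-[(E)-2-(4-methoxyphenyl)ethenyl]-9-borabicyclo[3.3.1]nonane; 8 3,4-dimethoxybenzaldehyde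
Product: 11 (4S)-4-benzyl-3-[(2S,4E)-2-[(S)-(3,4-dimethoxyphenyl)(hydroxy)methyl]-5-(4-methoxyphenyl)pent-4-enoyl]-1,3-oxazolidin-2-one, via boron (Z)-enolate 9 (not isolated), via boron aldolate 10 (not isolated)
Conditions: [Rh(OMe)(cod)]2 (2.5 mol %), toluene, 25–40 °C, slow addition of 4; then 8, −78 → 0 °C; pH 7 buffer, MeOH, 30% H2O2, 0 °C
Reagents that add atoms: none
Why: Proposed new method: transmetalation of 7 to Rh(I) gives a Rh–alkenyl species that should carbometalate the s-cis acrylimide 4 at C4 to an oxa-π-allyl rhodium enolate, which a second molecule of 7 intercepts by Rh-to-B exchange, releasing the 9-BBN (Z)-enolate 9 and regenerating Rh–alkenyl; 9 then adds to 8 through a closed six-membered chair (Zimmerman–Traxler) transition state. The closest known reaction types are the Rh-catalysed aprotic 1,4-addition of B-aryl-9-BBN reagents to enones, which delivers 9-BBN enolates that are trapped by aldehydes, and the dialkylboron Evans aldol of N-acyl oxazolidinones; new are the alkenyl group and the acrylimide acceptor. No ring of the product is closed. The Z enolate (enforced by A(1,3) strain against the oxazolidinone) with the aryl group of 8 equatorial fixes the syn relation of C1 and C2, and the (S)-benzyl group of the auxiliary, in the dipole-opposed rotamer that a boron carrying only the enolate and aldehyde oxygens requires, blocks one enolate face so that both centres form as (2S,3S) in the imide numbering; the E alkene is carried over from 7 with retention. The step needs 1,4- instead of 1,2-delivery of the alkenyl group, enolate transfer to boron faster than β-hydride elimination, and aldol through boron and not rhodium: the chelating s-cis acrylimide, the aprotic medium with Lewis acidic 9-BBN, and addition of 8 at −78 °C only after 4 is consumed are meant to secure these.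

Step 4
Reactants: 11 (4S)-4-benzyl-3-[(2S,4E)-2-[(S)-(3,4-dimethoxyphenyl)(hydroxy)methyl]-5-(4-methoxyphenyl)pent-4-enoyl]-1,3-oxazolidin-2-one
Product: 12 (4S)-4-benzyl-3-[(2S,4E)-2-[(S)-(3,4-dimethoxyphenyl)(triethylsilyloxy)methyl]-5-(4-methoxyphenyl)pent-4-enoyl]-1,3-oxazolidin-2-one
Conditions: TESOTf, 2,6-lutidine, CH2Cl2, −78 → 0 °C
Reagents that add atoms: triethylsilyl trifluoromethanesulfonate, CC[Si](CC)(CC)OS(=O)(=O)C(F)(F)F
Why: silyl triflate/lutidine silylation of a hindered secondary alcohol; the cold, base-buffered medium should allow neither retro-aldol cleavage nor epimerisation at C2.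

Step 5
Reactants: 12 (4S)-4-benzyl-3-[(2S,4E)-2-[(S)-(3,4-dimethoxyphenyl)(triethylsilyloxy)methyl]-5-(4-methoxyphenyl)pent-4-enoyl]-1,3-oxazolidin-2-one
Product: 13 (2R,4E)-2-[(S)-(3,4-dimethoxyphenyl)(triethylsilyloxy)methyl]-5-(4-methoxyphenyl)pent-4-en-1-ol
Conditions: LiBH4, MeOH (1.1 equiv), THF, 0 °C; aq. NaOH work-up
Reagents that add atoms: none
Why: reductive removal of the oxazolidinone auxiliary; hydride attacks the exocyclic imide carbonyl, the methanol-modified borohydride suppresses endocyclic cleavage, neither stereocentre is touched and auxiliary 1 is recovered.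

Step 6
Reactants: 14 (E)-but-2-enal (crotonaldehyde)
Product: 15 (Z)-2-iodobut-2-enal
Conditions: I2, K2CO3, DMAP (0.2 equiv), THF/H2O 1:1, rt
Reagents that add atoms: iodine, II
Why: amine-mediated α-iodination of an enal (conjugate addition of DMAP, iodination of the enolate, E1cB loss of DMAP) should give the more stable Z isomer, with CH3 trans to CHO and cis to iodine.

Step 7
Reactants: 15 (Z)-2-iodobut-2-enal
Product: 16 (Z)-2-iodobut-2-en-1-ol
Conditions: NaBH4, MeOH, 0 °C
Reagents that add atoms: none
Why: 1,2-reduction of the aldehyde by borohydride at 0 °C leaves the alkenyl iodide and its geometry intact.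

Step 8
Reactants: 16 (Z)-2-iodobut-2-en-1-ol
Product: 17 (Z)-tert-butyl[(2-iodobut-2-en-1-yl)oxy]dimethylsilane
Conditions: TBSCl, imidazole, CH2Cl2, rt
Reagents that add atoms: tert-butyldimethylsilyl chloride, CC(C)(C)[Si](C)(C)Cl
Why: standard imidazole-promoted silylation of a primary allylic alcohol.

Step 9
Reactants: 17 (Z)-tert-butyl[(2-iodobut-2-en-1-yl)oxy]dimethylsilane
Product: 20 (Z)-2-{[(tert-butyldimethylsilyl)oxy]methyl}but-2-enoic acid, via alkenyllithium 18 (not isolated), via lithium carboxylate 19 (not isolated)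
Conditions: t-BuLi (2.1 equiv), Et2O, −78 °C; CO2, −78 → 0 °C; 1 M HCl to pH 3, 0 °C
Reagents that add atoms: carbon dioxide, O=C=O
Why: iodine–lithium exchange on an alkenyl iodide and carboxylation of the alkenyllithium both proceed with retention at −78 °C, so CH3 ends cis to CO2H (Z).

Step 10
Reactants: 13 (2R,4E)-2-[(S)-(3,4-dimethoxyphenyl)(triethylsilyloxy)methyl]-5-(4-methoxyphenyl)pent-4-en-1-ol; 20 (Z)-2-{[(tert-butyldimethylsilyl)oxy]methyl}but-2-enoic acid
Product: 21 (2R,4E)-2-[(S)-(3,4-dimethoxyphenyl)(triethylsilyloxy)methyl]-5-(4-methoxyphenyl)pent-4-en-1-yl (Z)-2-{[(tert-butyldimethylsilyl)oxy]methyl}but-2-enoate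
Conditions: PPh3, DIAD, THF, 0 °C → rt
Reagents that add atoms: none
Why: Mitsunobu esterification activates the primary alcohol and not the acid, so the Z-configured unsaturated acid reacts only as a carboxylate nucleophile and cannot isomerise through an activated acyl species; SN2 at the C3 methylene leaves C1 and C2 alone.

Step 11
Reactants: 21 (2R,4E)-2-[(S)-(3,4-dimethoxyphenyl)(triethylsilyloxy)methyl]-5-(4-methoxyphenyl)pent-4-en-1-yl (Z)-2-{[(tert-butyldimethylsilyl)oxy]methyl}but-2-enoate
Product: 22 (2R,4E)-2-[(S)-(3,4-dimethoxyphenyl)(hydroxy)methyl]-5-(4-methoxyphenyl)pent-4-en-1-yl (2Z)-2-(hydroxymethyl)but-2-enoate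
Conditions: HF·pyridine, pyridine, THF, 0 °C → rt
Reagents that add atoms: none
Why: fluoride-driven cleavage of both Si–O bonds under buffered, mildly acidic conditions, which should avoid 1,3-acyl migration to the benzylic oxygen and ionisation at the electron-rich benzylic carbon.

**Compound list**

1 | (S)-4-benzyl-1,3-oxazolidin-2-one | O=C1N[C@@H](Cc2ccccc2)CO1 | starting material
2 | acryloyl chloride | C=CC(=O)Cl | starting material
3 | bromomagnesium amide of 1 | O=C1OC[C@H](Cc2ccccc2)N1[Mg]Br | intermediate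
4 | (S)-3-acryloyl-4-benzyl-1,3-oxazolidin-2-one | C=CC(=O)N1[C@@H](Cc2ccccc2)COC1=O | intermediate
5 | 1-ethynyl-4-methoxybenzene | C#Cc1ccc(OC)cc1 | starting material
6 | 9-borabicyclo[3.3.1]nonane (9-BBN-H, monomer) | B1C2CCCC1CCC2 | starting material
7 | 9-[(E)-2-(4-methoxyphenyl)ethenyl]-9-borabicyclo[3.3.1]nonane | COc1ccc(/C=C/B2C3CCCC2CCC3)cc1 | intermediate
8 | 3,4-dimethoxybenzaldehyde | COc1ccc(C=O)cc1OC | starting material
9 | boron (Z)-enolate: (4S)-4-benzyl-3-[(1Z,4E)-1-(9-borabicyclo[3.3.1]non-9-yloxy)-5-(4-methoxyphenyl)penta-1,4-dien-1-yl]-1,3-oxazolidin-2-one | COc1ccc(/C=C/C/C=C(\OB2C3CCCC2CCC3)N2[C@@H](Cc3ccccc3)COC2=O)cc1 | intermediate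
10 | boron aldolate: O-(9-borabicyclo[3.3.1]non-9-yl) derivative of 11 | O=C1OC[C@H](Cc2ccccc2)N1C(=O)[C@@H](C/C=C/c1ccc(OC)cc1)[C@H](OB1C2CCCC1CCC2)c1ccc(OC)c(OC)c1 | intermediate
11 | (4S)-4-benzyl-3-[(2S,4E)-2-[(S)-(3,4-dimethoxyphenyl)(hydroxy)methyl]-5-(4-methoxyphenyl)pent-4-enoyl]-1,3-oxazolidin-2-one | O=C1OC[C@H](Cc2ccccc2)N1C(=O)[C@@H](C/C=C/c1ccc(OC)cc1)[C@H](O)c1ccc(OC)c(OC)c1 | intermediate
12 | (4S)-4-benzyl-3-[(2S,4E)-2-[(S)-(3,4-dimethoxyphenyl)(triethylsilyloxy)methyl]-5-(4-methoxyphenyl)pent-4-enoyl]-1,3-oxazolidin-2-one | O=C1OC[C@H](Cc2ccccc2)N1C(=O)[C@@H](C/C=C/c1ccc(OC)cc1)[C@H](O[Si](CC)(CC)CC)c1ccc(OC)c(OC)c1 | intermediate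
13 | (2R,4E)-2-[(S)-(3,4-dimethoxyphenyl)(triethylsilyloxy)methyl]-5-(4-methoxyphenyl)pent-4-en-1-ol | OC[C@@H](C/C=C/c1ccc(OC)cc1)[C@H](O[Si](CC)(CC)CC)c1ccc(OC)c(OC)c1 | intermediate
14 | (E)-but-2-enal (crotonaldehyde) | C/C=C/C=O | starting material
15 | (Z)-2-iodobut-2-enal | C/C=C(/C=O)I | intermediate
16 | (Z)-2-iodobut-2-en-1-ol | C/C=C(/CO)I | intermediate
17 | (Z)-tert-butyl[(2-iodobut-2-en-1-yl)oxy]dimethylsilane | C/C=C(/CO[Si](C)(C)C(C)(C)C)I | intermediate
18 | alkenyllithium: 1-[(tert-butyldimethylsilyl)oxy]but-2-en-2-yllithium, CH3 cis to Li | C/C=C(/CO[Si](C)(C)C(C)(C)C)[Li] | intermediate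
19 | lithium (Z)-2-{[(tert-butyldimethylsilyl)oxy]methyl}but-2-enoate | C/C=C(/CO[Si](C)(C)C(C)(C)C)C(=O)[O-].[Li+] | intermediate
20 | (Z)-2-{[(tert-butyldimethylsilyl)oxy]methyl}but-2-enoic acid | C/C=C(/CO[Si](C)(C)C(C)(C)C)C(=O)O | intermediate
21 | (2R,4E)-2-[(S)-(3,4-dimethoxyphenyl)(triethylsilyloxy)methyl]-5-(4-methoxyphenyl)pent-4-en-1-yl (Z)-2-{[(tert-butyldimethylsilyl)oxy]methyl}but-2-enoate | C/C=C(/CO[Si](C)(C)C(C)(C)C)C(=O)OC[C@@H](C/C=C/c1ccc(OC)cc1)[C@H](O[Si](CC)(CC)CC)c1ccc(OC)c(OC)c1 | intermediate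
22 | (2R,4E)-2-[(S)-(3,4-dimethoxyphenyl)(hydroxy)methyl]-5-(4-methoxyphenyl)pent-4-en-1-yl (2Z)-2-(hydroxymethyl)but-2-enoate | C/C=C(/CO)C(=O)OC[C@@H](C/C=C/c1ccc(OC)cc1)[C@H](O)c1ccc(OC)c(OC)c1 | target

**Step count and risks**

Total step count: 11. Longest linear sequence: 6 steps (1, 3, 4, 5, 10, 11; the branches through step 2 and through steps 6–9 are no longer).

Steps most likely to fail:

1. Step 3 (proposed new method). β-Hydride elimination from the carbon-bound rhodium enolate (a Heck-type outcome) or oligomerisation of the acrylimide may outrun enolate transfer to boron. An aldol through a rhodium-bound or chelated enolate would erode facial selectivity. The fallback uses known chemistry, sets out from 1 and 8, and comes back at 11. Compound 1 is N-acylated with pent-4-enoyl chloride (Et3N, cat. DMAP, CH2Cl2) to (S)-4-benzyl-3-(pent-4-enoyl)-1,3-oxazolidin-2-one F1. Soft enolisation with Bu2BOTf and iPr2NEt (CH2Cl2, −78 → 0 °C) gives the dibutylboron (Z)-enolate F2, which adds to 8 to give the dibutylboron aldolate F3. Oxidative work-up (pH 7 buffer, MeOH, H2O2) then gives the Evans syn aldol (4S)-4-benzyl-3-[(2S)-2-[(S)-(3,4-dimethoxyphenyl)(hydroxy)methyl]pent-4-enoyl]-1,3-oxazolidin-2-one F4. Cross-metathesis of F4 with 1-ethenyl-4-methoxybenzene (second-generation Ru–NHC benzylidene catalyst, CH2Cl2, 40 °C) should install the (E)-4-methoxystyryl terminus and give 11.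

2. Step 10. Displacement at the β-branched alkoxyphosphonium carbon may be slow, so that acylation of the reduced azodicarboxylate consumes the acid. The fallback sets out from 13 and 17 and comes back at 21: palladium-catalysed carbonylative esterification of the alkenyl iodide 17 with alcohol 13 (Pd(OAc)2, Xantphos, CO 1 atm, Et3N, toluene, 70 °C). This forms the acyl–carbon bond with retention of alkene geometry and needs neither the free acid nor alcohol activation. It makes no compound outside the list, entered below as none F0.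

3. Step 9. The alkenyllithium may lose silanolate by β-elimination (allene formation) or add twice to carbon dioxide before the quench is complete. The fallback sets out from 17 and comes back at 20. Palladium-catalysed methoxycarbonylation of 17 (Pd(OAc)2, PPh3, CO 1 atm, MeOH, Et3N, DMF, 60 °C) gives methyl (Z)-2-{[(tert-butyldimethylsilyl)oxy]methyl}but-2-enoate F5 with retention of geometry. Saponification (LiOH, THF/H2O, 0 °C → rt) passes through the lithium carboxylate 19, and acidification to pH 3 gives 20.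

Further compounds
F1 | step 3 | (S)-4-benzyl-3-(pent-4-enoyl)-1,3-oxazolidin-2-one | C=CCCC(=O)N1[C@@H](Cc2ccccc2)COC1=O
F2 | step 3 | dibutylboron (Z)-enolate of F1 | C=CC/C=C(\OB(CCCC)CCCC)N1[C@@H](Cc2ccccc2)COC1=O
F3 | step 3 | dibutylboron aldolate (O-dibutylboryl derivative of F4) | O=C1OC[C@H](Cc2ccccc2)N1C(=O)[C@@H](CC=C)[C@H](OB(CCCC)CCCC)c1ccc(OC)c(OC)c1
F4 | step 3 | (4S)-4-benzyl-3-[(2S)-2-[(S)-(3,4-dimethoxyphenyl)(hydroxy)methyl]pent-4-enoyl]-1,3-oxazolidin-2-one | O=C1OC[C@H](Cc2ccccc2)N1C(=O)[C@@H](CC=C)[C@H](O)c1ccc(OC)c(OC)c1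
F5 | step 9 | methyl (Z)-2-{[(tert-butyldimethylsilyl)oxy]methyl}but-2-enoate | C/C=C(/CO[Si](C)(C)C(C)(C)C)C(=O)OC
F0 | step 10 | none | none
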